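## Retrosynthetic overview

1. Target: (1R,4Z,5R,7S)-5-(4-hydroxybenzyl)-4-(4-hydroxybenzylidene)-1,7-dimethyl-6,8-dioxa-3-azabicyclo[3.2.1]octan-2-one. Locants used below: C1 (quaternary C–CH3), C2 (lactam C=O), N3, C4 (enamide carbon), C5 (ketal carbon), O6, C7 (CH–CH3), O8.
2. Feature carrying the strategy: the 1,3-dioxolane ring C1–O8–C5–O6–C7 can be read as a ketone (C5=O6) laid across an epoxide (C1–O8–C7). C7 is the epoxide carbon remote from the carboxyl carbon C2, so it is the carbon a nucleophile opens, with inversion.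
3. Disconnections, backwards: O–Si cleavage; N3–C4 by 6-exo-dig anti-hydroamidation of a C5-alkynyl group by the C2 carboxamide; O6–C7 and C5–O8 together by BF3-catalysed epoxide–ketone (3+2) annulation of a glycidic ester with an ynone.
4. Fragments: the glycidic ester from methyl angelate (reduction, Sharpless epoxidation, oxidation, esterification); the ynone from the Weinreb amide of 4-hydroxyphenylacetic acid and the acetylide made from 4-iodophenol and ethynyltrimethylsilane.
5. Ring order: dioxolane first (step 11), lactam second (step 13). Phenols are carried as triisopropylsilyl (TIPS) ethers, which should tolerate methanolic ammonia and KOtBu better than smaller silyl groups.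

Key step: step 11

## Route

Step 1
Reactants: 1 methyl angelate [methyl (Z)-2-methylbut-2-enoate]
Product: 2 (Z)-2-methylbut-2-en-1-ol
Conditions: iBu2AlH (2.2 equiv), CH2Cl2, −78 °C; aqueous potassium sodium tartrate work-up
Reagents that add atoms: none
Why: Ester-to-alcohol reduction with iBu2AlH at −78 °C is a 1,2-hydride delivery that leaves the Z-trisubstituted alkene and its geometry untouched, so the Z-allylic alcohol needed for the epoxidation should result.

Step 2
Reactants: 2 (Z)-2-methylbut-2-en-1-ol
Product: 3 [(2S,3R)-2,3-dimethyloxiran-2-yl]methanol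
Conditions: Ti(OiPr)4 (10 mol %), L-(+)-diethyl tartrate (12 mol %), t-BuOOH, 4 Å MS, CH2Cl2, −20 °C
Reagents that add atoms: tert-butyl hydroperoxide, CC(C)(C)OO
Why: Sharpless asymmetric epoxidation: syn transfer of oxygen from the titanium-bound peroxide keeps the alkene geometry (the two methyl groups end up trans on the oxirane), and the L-(+)-tartrate ligand selects the alkene face that gives the 2S,3R epoxy alcohol, as it does for other (Z)-allylic alcohols.

Step 3
Reactants: 3 [(2S,3R)-2,3-dimethyloxiran-2-yl]methanol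
Product: 4 (2R,3R)-2,3-dimethyloxirane-2-carboxylic acid
Conditions: RuCl3·xH2O (2 mol %), NaIO4 (3 equiv), MeCN/EtOAc/H2O, 0 °C → rt; crude acid used directly
Reagents that add atoms: sodium periodate, [Na+].[O-]I(=O)(=O)=O; water, O
Why: RuO4 generated catalytically from RuCl3 and NaIO4 oxidises the primary alcohol through the aldehyde hydrate to the acid without opening the oxirane (ruthenium-catalysed periodate oxidation); the stereocentres are untouched and the C2 descriptor changes from S to R only because the carboxyl group now outranks C3.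

Step 4
Reactants: 4 (2R,3R)-2,3-dimethyloxirane-2-carboxylic acid
Product: 5 methyl (2R,3R)-2,3-dimethyloxirane-2-carboxylate
Conditions: MeI, KHCO3, DMF, rt
Reagents that add atoms: iodomethane, CI
Why: Carboxylate O-alkylation (SN2 on iodomethane) with the weak base KHCO3 esterifies the acid without opening the epoxide or touching either stereocentre.

Step 5
Reactants: 6 4-hydroxyphenylacetic acid
Product: 7 2-(4-hydroxyphenyl)-N-methoxy-N-methylacetamide
Conditions: MeNH(OMe)·HCl, EDC·HCl, N-methylmorpholine, CH2Cl2, 0 °C → rt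
Reagents that add atoms: N,O-dimethylhydroxylamine hydrochloride, CNOC.Cl
Why: Carbodiimide amide coupling; the O-acylisourea is intercepted by the amine far faster than by the phenol, so the Weinreb amide should form without phenol protection.

Step 6
Reactants: 7 2-(4-hydroxyphenyl)-N-methoxy-N-methylacetamide
Product: 8 N-methoxy-N-methyl-2-(4-TIPSO-phenyl)acetamide
Conditions: TIPSCl, imidazole, DMF, rt
Reagents that add atoms: chlorotriisopropylsilane, CC(C)[Si](Cl)(C(C)C)C(C)C
Why: Imidazole-promoted silylation of the phenol (silyl ether formation) installs the bulky aryl silyl ether that should resist the acetylide, BF3, ammonia and KOtBu used later.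

Step 7
Reactants: 9 4-iodophenol
Product: 10 (4-iodophenoxy)triisopropylsilane
Conditions: TIPSCl, imidazole, DMF, rt
Reagents that add atoms: chlorotriisopropylsilane, CC(C)[Si](Cl)(C(C)C)C(C)C
Why: Imidazole-promoted phenol silylation (silyl ether formation) masks the acidic OH before the coupling and organolithium steps.

Step 8
Reactants: 10 (4-iodophenoxy)triisopropylsilane; 11 ethynyltrimethylsilane
Product: 12 trimethyl[(4-TIPSO-phenyl)ethynyl]silane
Conditions: PdCl2(PPh3)2 (2 mol %), CuI (4 mol %), Et3N, THF, rt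
Reagents that add atoms: none
Why: Sonogashira coupling: oxidative addition of the aryl iodide to zerovalent palladium and transmetalation from the copper acetylide proceed at room temperature, and the C-silyl group prevents a second arylation.

Step 9
Reactants: 12 trimethyl[(4-TIPSO-phenyl)ethynyl]silane
Product: 13 (4-ethynylphenoxy)triisopropylsilane
Conditions: K2CO3 (0.2 equiv), MeOH/THF, 0 °C
Reagents that add atoms: none
Why: Methoxide-catalysed protodesilylation cleaves the alkynyl C–SiMe3 bond much faster than the hindered aryl O–Si(iPr)3 bond, so the terminal alkyne should be freed selectively.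

Step 10
Reactants: 13 (4-ethynylphenoxy)triisopropylsilane; 8 N-methoxy-N-methyl-2-(4-TIPSO-phenyl)acetamide
Product: 16 1,4-bis(4-TIPSO-phenyl)but-3-yn-2-one, via lithium arylacetylide 14 (not isolated), via tetrahedral lithium adduct 15 (not isolated)
Conditions: n-BuLi, THF, −78 °C; then 8, −78 → 0 °C; aq. NH4Cl
Reagents that add atoms: none
Why: Weinreb ketone synthesis: acetylide 14 adds once to the N-methoxy-N-methylamide and the chelated adduct 15 holds until the quench, so over-addition is excluded; a small excess of 14 offsets competing deprotonation of the benzylic CH2.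

Step 11
Reactants: 5 methyl (2R,3R)-2,3-dimethyloxirane-2-carboxylate; 16 1,4-bis(4-TIPSO-phenyl)but-3-yn-2-one
Product: 17 methyl (2R,4R,5S)-4,5-dimethyl-2-(4-TIPSO-benzyl)-2-[(4-TIPSO-phenyl)ethynyl]-1,3-dioxolane-4-carboxylate
Conditions: BF3·OEt2 (30 mol %), CH2Cl2, −40 → 0 °C; 5 added slowly to 16 (2 equiv); held at 0 °C, then Et3N quench; chromatography, recovered C2 epimer returned to BF3·OEt2 in CH2Cl2
Reagents that add atoms: none
Why: BF3 binds the oxirane oxygen of 5, the carbonyl oxygen of 16 attacks the CH(CH3) carbon from the face opposite the breaking C–O bond, and the boron-bound tertiary alkoxide then collapses onto the alkynyl-stabilised oxocarbenium carbon and releases BF3. The closest known reaction type is the Lewis acid-catalysed conversion of epoxides and ketones into 1,3-dioxolanes, which runs with inversion at the attacked carbon. The one ring formed is the dioxolane, closed by a formally 5-endo-trig attack of oxygen on the oxocarbenium carbon, the same closure as in an acid-catalysed ketalisation of a 1,2-diol. Dioxolane C5 (target C7) is set by this backside displacement (3R in 5 becomes 5S), dioxolane C4 (target C1) keeps the configuration of 5 because its C–O bond is never broken, and the ketal carbon C2 (target C5) is not controlled in the ring closure but is equilibrated by BF3 through reversible reopening to the oxocarbenium ion. The step needs attack at the secondary carbon and not at the ester-bearing quaternary carbon, which the ester secures by destabilising positive charge at its α-carbon and the full substitution there reinforces; slow addition of 5 to excess, recoverable 16 should keep ketone capture ahead of rearrangement of the activated epoxide. The 2R epimer 17 (alkyne cis to the ester, the only arrangement that can lactamise) should be separable by chromatography from its C2 epimer, and that epimer is returned to BF3·OEt2 so that it re-equilibrates to more 17.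

Step 12
Reactants: 17 methyl (2R,4R,5S)-4,5-dimethyl-2-(4-TIPSO-benzyl)-2-[(4-TIPSO-phenyl)ethynyl]-1,3-dioxolane-4-carboxylate
Product: 18 (2R,4R,5S)-4,5-dimethyl-2-(4-TIPSO-benzyl)-2-[(4-TIPSO-phenyl)ethynyl]-1,3-dioxolane-4-carboxamide
Conditions: NH3 (7 M in MeOH), sealed tube, 50 °C
Reagents that add atoms: ammonia, N
Why: Ester aminolysis: the α-oxygen activates the methyl ester toward ammonia, the carboxyl-bearing carbon is fully substituted so no epimerisation is possible, and the ketal, alkyne and aryl silyl ethers should be inert to neutral ammonia.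

Step 13
Reactants: 18 (2R,4R,5S)-4,5-dimethyl-2-(4-TIPSO-benzyl)-2-[(4-TIPSO-phenyl)ethynyl]-1,3-dioxolane-4-carboxamide
Product: 19 (1R,4Z,5R,7S)-1,7-dimethyl-5-(4-TIPSO-benzyl)-4-(4-TIPSO-benzylidene)-6,8-dioxa-3-azabicyclo[3.2.1]octan-2-one
Conditions: KOtBu (1.2 equiv), THF, 0 °C → rt; aq. NH4Cl
Reagents that add atoms: none
Why: Base-mediated intramolecular anti-hydroamidation: the potassium amidate, held cis to the alkynyl group on the dioxolane, attacks through nitrogen the alkyne carbon attached to the ketal carbon in a 6-exo-dig closure (charge developing on the aryl-bearing carbon, helped inductively by the two ketal oxygens), and protonation of the vinyl anion trans to nitrogen gives the Z-enamide, which is also the isomer that keeps the aryl group away from the ketal carbon.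

Step 14
Reactants: 19 (1R,4Z,5R,7S)-1,7-dimethyl-5-(4-TIPSO-benzyl)-4-(4-TIPSO-benzylidene)-6,8-dioxa-3-azabicyclo[3.2.1]octan-2-one
Product: 20 leptochartamide B
Conditions: Bu4NF (2.5 equiv), AcOH (2.5 equiv), THF, 0 °C
Reagents that add atoms: none
Why: Fluoride-induced silyl ether cleavage, buffered with acetic acid, should free both phenols while the bicyclic ketal, the lactam and the Z-enamide are stable to these conditions, giving the target.

## Compound list

1 | methyl angelate, methyl (Z)-2-methylbut-2-enoate | C/C=C(/C)C(=O)OC | starting material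
2 | (Z)-2-methylbut-2-en-1-ol | C/C=C(/C)CO | intermediate
3 | [(2S,3R)-2,3-dimethyloxiran-2-yl]methanol | C[C@H]1O[C@@]1(C)CO | intermediate
4 | (2R,3R)-2,3-dimethyloxirane-2-carboxylic acid | C[C@H]1O[C@@]1(C)C(=O)O | intermediate
5 | methyl (2R,3R)-2,3-dimethyloxirane-2-carboxylate | C[C@H]1O[C@@]1(C)C(=O)OC | intermediate
6 | 4-hydroxyphenylacetic acid | OC(=O)Cc1ccc(O)cc1 | starting material
7 | 2-(4-hydroxyphenyl)-N-methoxy-N-methylacetamide | CON(C)C(=O)Cc1ccc(O)cc1 | intermediate
8 | N-methoxy-N-methyl-2-{4-[(triisopropylsilyl)oxy]phenyl}acetamide | CON(C)C(=O)Cc1ccc(O[Si](C(C)C)(C(C)C)C(C)C)cc1 | intermediate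
9 | 4-iodophenol | Oc1ccc(I)cc1 | starting material
10 | (4-iodophenoxy)triisopropylsilane | CC(C)[Si](Oc1ccc(I)cc1)(C(C)C)C(C)C | intermediate
11 | ethynyltrimethylsilane | C#C[Si](C)(C)C | starting material
12 | trimethyl({4-[(triisopropylsilyl)oxy]phenyl}ethynyl)silane | CC(C)[Si](Oc1ccc(C#C[Si](C)(C)C)cc1)(C(C)C)C(C)C | intermediate
13 | (4-ethynylphenoxy)triisopropylsilane | C#Cc1ccc(O[Si](C(C)C)(C(C)C)C(C)C)cc1 | intermediate
14 | lithium {4-[(triisopropylsilyl)oxy]phenyl}acetylide (not isolated) | [Li]C#Cc1ccc(O[Si](C(C)C)(C(C)C)C(C)C)cc1 | intermediate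
15 | lithium 2-[methoxy(methyl)amino]-1,4-bis{4-[(triisopropylsilyl)oxy]phenyl}but-3-yn-2-olate (not isolated) | [Li+].[O-]C(Cc1ccc(O[Si](C(C)C)(C(C)C)C(C)C)cc1)(C#Cc1ccc(O[Si](C(C)C)(C(C)C)C(C)C)cc1)N(C)OC | intermediate
16 | 1,4-bis{4-[(triisopropylsilyl)oxy]phenyl}but-3-yn-2-one | O=C(Cc1ccc(O[Si](C(C)C)(C(C)C)C(C)C)cc1)C#Cc1ccc(O[Si](C(C)C)(C(C)C)C(C)C)cc1 | intermediate
17 | methyl (2R,4R,5S)-4,5-dimethyl-2-{4-[(triisopropylsilyl)oxy]benzyl}-2-({4-[(triisopropylsilyl)oxy]phenyl}ethynyl)-1,3-dioxolane-4-carboxylate | C[C@@H]1O[C@](C#Cc2ccc(O[Si](C(C)C)(C(C)C)C(C)C)cc2)(Cc2ccc(O[Si](C(C)C)(C(C)C)C(C)C)cc2)O[C@@]1(C)C(=O)OC | intermediate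
18 | (2R,4R,5S)-4,5-dimethyl-2-{4-[(triisopropylsilyl)oxy]benzyl}-2-({4-[(triisopropylsilyl)oxy]phenyl}ethynyl)-1,3-dioxolane-4-carboxamide | C[C@@H]1O[C@](C#Cc2ccc(O[Si](C(C)C)(C(C)C)C(C)C)cc2)(Cc2ccc(O[Si](C(C)C)(C(C)C)C(C)C)cc2)O[C@@]1(C)C(N)=O | intermediate
19 | (1R,4Z,5R,7S)-1,7-dimethyl-5-{4-[(triisopropylsilyl)oxy]benzyl}-4-{4-[(triisopropylsilyl)oxy]benzylidene}-6,8-dioxa-3-azabicyclo[3.2.1]octan-2-one | C[C@@H]1O[C@]2(Cc3ccc(O[Si](C(C)C)(C(C)C)C(C)C)cc3)O[C@@]1(C)C(=O)N/C2=C\c1ccc(O[Si](C(C)C)(C(C)C)C(C)C)cc1 | intermediate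
20 | leptochartamide B, (1R,4Z,5R,7S)-5-(4-hydroxybenzyl)-4-(4-hydroxybenzylidene)-1,7-dimethyl-6,8-dioxa-3-azabicyclo[3.2.1]octan-2-one | C[C@@H]1O[C@]2(Cc3ccc(O)cc3)O[C@@]1(C)C(=O)N/C2=C\c1ccc(O)cc1 | target

## Step count and risk

Total step count: 14. Longest linear sequence: 8 steps (steps 7, 8, 9, 10, 11, 12, 13, 14 from 4-iodophenol; equally steps 1–4 and 11–14 from methyl angelate).

Steps most likely to fail:

Step 11. Capture of the BF3-activated epoxide by the weakly nucleophilic, conjugated carbonyl oxygen may be slower than 1,2-shift (Meinwald rearrangement) or oligomerisation of the epoxide and Lewis acid-induced self-condensation of the enolisable ynone. In addition, the ketal carbon forms without facial control, so part of the material must be separated and re-equilibrated. The fallback sets out from 5 and 16 and returns at 17. It separates the two C–O bond formations. Epoxide 5 is opened with water (HClO4 cat., THF/H2O, rt), which attacks the same secondary carbon with inversion, to give methyl (2R,3S)-2,3-dihydroxy-2-methylbutanoate F1. Both hydroxyl groups are silylated (TMSOTf, 2,6-lutidine, CH2Cl2, 0 °C) to methyl (2R,3S)-2-methyl-2,3-bis[(trimethylsilyl)oxy]butanoate F2. Noyori ketalisation of 16 with F2 (TMSOTf cat., CH2Cl2, −78 → −20 °C) then closes the dioxolane as 17, again together with its C2 epimer, which is handled as in step 11.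

Step 13. Addition of the amidate to an electron-rich, unactivated aryl alkyne may be slow. Attack of the alkoxide on the aryl silyl ethers would generate phenoxides that deactivate the alkyne further, and O-attack of the ambident amidate would lead to the cyclic imidate. The fallback sets out from 17 and returns at 19. It replaces hydroamidation by oxygen cyclisation followed by O-to-N exchange. Me3SnOH (1,2-dichloroethane, 70 °C) cleaves the methyl ester to (2R,4R,5S)-4,5-dimethyl-2-(4-TIPSO-benzyl)-2-[(4-TIPSO-phenyl)ethynyl]-1,3-dioxolane-4-carboxylic acid F3. Ph3PAuCl/AgOTf (cat., CH2Cl2, rt) adds the carboxylic acid across the alkyne (6-exo-dig, anti) to give the enol lactone (1R,4Z,5R,7S)-1,7-dimethyl-5-(4-TIPSO-benzyl)-4-(4-TIPSO-benzylidene)-3,6,8-trioxabicyclo[3.2.1]octan-2-one F4. Ammonia in methanol opens the enol lactone, and the liberated ketone is captured by the new amide as the hydroxy lactam (1R,5R,7S)-4-hydroxy-1,7-dimethyl-4,5-bis(4-TIPSO-benzyl)-6,8-dioxa-3-azabicyclo[3.2.1]octan-2-one F5. Dehydration (PPTS cat., toluene, 4 Å MS, 60 °C) should give 19, the Z-enamide being the less strained isomer.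

Step 12. Attack of ammonia at an ester carbonyl on a fully substituted carbon may be too slow, and forcing it may strip the aryl silyl ethers. The fallback sets out from 17 and returns at 18. It activates the acid in place of direct aminolysis. The ester is cleaved with Me3SnOH as above to the carboxylic acid F3. 1,1'-Carbonyldiimidazole (THF, rt) converts it into the acyl imidazole 1-{[(2R,4R,5S)-4,5-dimethyl-2-(4-TIPSO-benzyl)-2-[(4-TIPSO-phenyl)ethynyl]-1,3-dioxolan-4-yl]carbonyl}imidazole F6. Ammonia (0.5 M in 1,4-dioxane, rt) then gives 18.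

Further compounds

F1 | step 11 | methyl (2R,3S)-2,3-dihydroxy-2-methylbutanoate | C[C@H](O)[C@@](C)(O)C(=O)OC
F2 | step 11 | methyl (2R,3S)-2-methyl-2,3-bis[(trimethylsilyl)oxy]butanoate | C[C@H](O[Si](C)(C)C)[C@@](C)(O[Si](C)(C)C)C(=O)OC
F3 | step 13 | (2R,4R,5S)-4,5-dimethyl-2-{4-[(triisopropylsilyl)oxy]benzyl}-2-({4-[(triisopropylsilyl)oxy]phenyl}ethynyl)-1,3-dioxolane-4-carboxylic acid | C[C@@H]1O[C@](C#Cc2ccc(O[Si](C(C)C)(C(C)C)C(C)C)cc2)(Cc2ccc(O[Si](C(C)C)(C(C)C)C(C)C)cc2)O[C@@]1(C)C(=O)O
F4 | step 13 | (1R,4Z,5R,7S)-1,7-dimethyl-5-{4-[(triisopropylsilyl)oxy]benzyl}-4-{4-[(triisopropylsilyl)oxy]benzylidene}-3,6,8-trioxabicyclo[3.2.1]octan-2-one | C[C@@H]1O[C@]2(Cc3ccc(O[Si](C(C)C)(C(C)C)C(C)C)cc3)O[C@@]1(C)C(=O)O/C2=C\c1ccc(O[Si](C(C)C)(C(C)C)C(C)C)cc1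
F5 | step 13 | (1R,5R,7S)-4-hydroxy-1,7-dimethyl-4,5-bis{4-[(triisopropylsilyl)oxy]benzyl}-6,8-dioxa-3-azabicyclo[3.2.1]octan-2-one (mixture at C4) | C[C@@H]1O[C@]2(Cc3ccc(O[Si](C(C)C)(C(C)C)C(C)C)cc3)O[C@@]1(C)C(=O)NC2(O)Cc1ccc(O[Si](C(C)C)(C(C)C)C(C)C)cc1
F6 | step 12 | 1-{[(2R,4R,5S)-4,5-dimethyl-2-{4-[(triisopropylsilyl)oxy]benzyl}-2-({4-[(triisopropylsilyl)oxy]phenyl}ethynyl)-1,3-dioxolan-4-yl]carbonyl}imidazole | C[C@@H]1O[C@](C#Cc2ccc(O[Si](C(C)C)(C(C)C)C(C)C)cc2)(Cc2ccc(O[Si](C(C)C)(C(C)C)C(C)C)cc2)O[C@@]1(C)C(=O)n1ccnc1
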